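**Retrosynthetic overview**

1. Target 16 comes from its tri-O-benzyl ether 15 by hydrogenolysis. The butenolide is numbered O1, C2(=O), C3(OMe), C4(aryl), C5(quaternary: CO2Me, CH2-chroman).
2. Key disconnection C4–C5: the butenolide ring is closed last by an enantioconvergent, palladium-catalysed intramolecular α-alkenylation of silyl ketene acetal 14. Enabling feature: C5 lies between O1 and the CO2Me carbonyl (an α-acyloxy ester carbon) and is the only enolisable position, because C3(OMe)=C4(Ar) is a tetrasubstituted enol ether, i.e. the enol triflate of a β-keto ester.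
3. The O1–C2 ester is made by Mitsunobu union of two fragments of similar size: acid 12 and hydroxy ester 7 (C2-epimer mixture, deliberately uncontrolled).
4. Acid 12: Claisen acylation of tert-butyl methoxyacetate, chelation-controlled enol triflation, acidolysis. Hydroxy ester 7: bromochromene 1, Jacobsen epoxidation (sets the chroman carbinol centre), hydride opening, benzylation, aryl Grignard/CuI opening of methyl glycidate.
5. Ring order: the chroman ring is bought with 1 (a temporary oxirane is fused to it in step 1 and opened in step 2); the butenolide ring is formed in step 10.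

Key step: step 10

Remark: compounds 1, 5, 8 and 9 are assumed to be catalogue items; 5 is used as the racemate because the centre it creates is erased in step 9.

**Route**

Step 1
Reactants: 1 6-bromo-2,2-dimethyl-2H-chromene
Product: 2 (3R,4R)-6-bromo-3,4-epoxy-2,2-dimethylchromane
Conditions: (R,R)-N,N'-bis(3,5-di-tert-butylsalicylidene)-1,2-cyclohexanediaminomanganese chloride (4 mol%), 4-phenylpyridine N-oxide (20 mol%), aq. NaOCl (pH 11.3), CH2Cl2, 0 °C
Reagents that add atoms: sodium hypochlorite, [Na+].[O-]Cl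
Why: Jacobsen–Katsuki epoxidation of a 2,2-dimethylchromene, a privileged cis-alkene class for this catalyst; the (R,R)-catalyst should deliver oxygen to the face that gives the (3R,4R)-epoxide and so sets the chroman C3 centre.

Step 2
Reactants: 2 (3R,4R)-6-bromo-3,4-epoxy-2,2-dimethylchromane
Product: 3 (3R)-6-bromo-2,2-dimethyl-3,4-dihydro-2H-chromen-3-ol
Conditions: LiAlH4, THF, 0 °C; aqueous work-up
Reagents that add atoms: none
Why: Regioselective SN2 hydride opening of the epoxide at the benzylic C4 (C3 is shielded by the gem-dimethyl group); the C3–O bond is not touched, so the (R) configuration is kept.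

Step 3
Reactants: 3 (3R)-6-bromo-2,2-dimethyl-3,4-dihydro-2H-chromen-3-ol
Product: 4 (3R)-3-(benzyloxy)-6-bromo-2,2-dimethyl-3,4-dihydro-2H-chromene
Conditions: NaH, BnBr, Bu4NI (cat.), DMF, 0 °C to rt
Reagents that add atoms: benzyl bromide, BrCc1ccccc1
Why: Williamson etherification of the sodium alkoxide; no bond to the stereocentre is broken.

Step 4
Reactants: 4 (3R)-3-(benzyloxy)-6-bromo-2,2-dimethyl-3,4-dihydro-2H-chromene; 5 methyl oxirane-2-carboxylate (racemic methyl glycidate)
Product: 7 methyl (2RS)-3-[(3R)-3-(benzyloxy)-2,2-dimethyl-3,4-dihydro-2H-chromen-6-yl]-2-hydroxypropanoate, via arylmagnesium bromide 6 (not isolated)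
Conditions: Mg, THF, reflux; then CuI (10 mol%), 5, THF, −40 °C; aq. NH4Cl
Reagents that add atoms: none
Why: Copper-catalysed SN2 opening of the terminal epoxide carbon of the glycidate by the aryl Grignard reagent should outrun addition to the ester at −40 °C; the new carbinol centre is left as an epimer mixture on purpose.

Step 5
Reactants: 8 tert-butyl 2-methoxyacetate; 9 3,4-bis(benzyloxy)benzoyl chloride
Product: 10 tert-butyl (2RS)-3-[3,4-bis(benzyloxy)phenyl]-2-methoxy-3-oxopropanoate
Conditions: LiN(SiMe3)2 (2.1 equiv), THF, −78 °C; then 9, −78 to 0 °C; aq. NH4Cl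
Reagents that add atoms: none
Why: Crossed Claisen condensation (C-acylation of the lithium ester enolate by a non-enolisable aroyl chloride); the second equivalent of base stores the product as its enolate.

Step 6
Reactants: 10 tert-butyl (2RS)-3-[3,4-bis(benzyloxy)phenyl]-2-methoxy-3-oxopropanoate
Product: 11 tert-butyl (2E)-3-[3,4-bis(benzyloxy)phenyl]-2-methoxy-3-{[(trifluoromethyl)sulfonyl]oxy}prop-2-enoate
Conditions: Tf2O, Et3N, LiOTf, CH2Cl2, 0 °C
Reagents that add atoms: trifluoromethanesulfonic anhydride, O=S(=O)(OS(=O)(=O)C(F)(F)F)C(F)(F)F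
Why: Chelation-controlled enol triflation of a β-keto ester: the lithium chelate holds the enolate oxygen cis to the ester carbonyl, so O-sulfonylation should place OTf cis to the ester (2E), the geometry needed for ring closure.

Step 7
Reactants: 11 tert-butyl (2E)-3-[3,4-bis(benzyloxy)phenyl]-2-methoxy-3-{[(trifluoromethyl)sulfonyl]oxy}prop-2-enoate
Product: 12 (2E)-3-[3,4-bis(benzyloxy)phenyl]-2-methoxy-3-{[(trifluoromethyl)sulfonyl]oxy}prop-2-enoic acid
Conditions: CF3CO2H, CH2Cl2, 0 °C to rt
Reagents that add atoms: none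
Why: Acidolysis of the tert-butyl ester with loss of isobutene; the enol triflate, the methyl enol ether and the aryl benzyl ethers are stable to acid under these conditions.

Step 8
Reactants: 12 (2E)-3-[3,4-bis(benzyloxy)phenyl]-2-methoxy-3-{[(trifluoromethyl)sulfonyl]oxy}prop-2-enoic acid; 7 methyl (2RS)-3-[(3R)-3-(benzyloxy)-2,2-dimethyl-3,4-dihydro-2H-chromen-6-yl]-2-hydroxypropanoate
Product: 13 methyl (2RS)-3-[(3R)-3-(benzyloxy)-2,2-dimethyl-3,4-dihydro-2H-chromen-6-yl]-2-{[(2E)-3-[3,4-bis(benzyloxy)phenyl]-2-methoxy-3-{[(trifluoromethyl)sulfonyl]oxy}prop-2-enoyl]oxy}propanoate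
Conditions: PPh3, DIAD, THF, 0 °C to rt
Reagents that add atoms: none
Why: Mitsunobu esterification: the carboxylate displaces the activated secondary hydroxyl by SN2, which avoids acyl activation of the hindered tetrasubstituted acrylic acid; inversion at C2 is irrelevant for an epimer mixture.

Step 9
Reactants: 13 methyl (2RS)-3-[(3R)-3-(benzyloxy)-2,2-dimethyl-3,4-dihydro-2H-chromen-6-yl]-2-{[(2E)-3-[3,4-bis(benzyloxy)phenyl]-2-methoxy-3-{[(trifluoromethyl)sulfonyl]oxy}prop-2-enoyl]oxy}propanoate
Product: 14 (1E/Z)-3-[(3R)-3-(benzyloxy)-2,2-dimethyl-3,4-dihydro-2H-chromen-6-yl]-1-methoxy-1-[(trimethylsilyl)oxy]prop-1-en-2-yl (2E)-3-[3,4-bis(benzyloxy)phenyl]-2-methoxy-3-{[(trifluoromethyl)sulfonyl]oxy}prop-2-enoate (used crude)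
Conditions: LiN(SiMe3)2, Me3SiCl (in situ quench), THF, −78 °C; filtration under argon
Reagents that add atoms: chlorotrimethylsilane, C[Si](C)(C)Cl
Why: Kinetic deprotonation at C5, the only acidic C–H, with immediate O-silylation (silyl ketene acetal formation as in the first stage of an Ireland–Claisen rearrangement) should trap the enolate before a 1,2-acyl shift can occur; both C5 epimers give the same ketene acetal mixture.

Step 10
Reactants: 14 silyl ketene acetal (E/Z mixture)
Product: 15 methyl (2S)-2-{[(3R)-3-(benzyloxy)-2,2-dimethyl-3,4-dihydro-2H-chromen-6-yl]methyl}-3-[3,4-bis(benzyloxy)phenyl]-4-methoxy-5-oxo-2,5-dihydrofuran-2-carboxylate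
Conditions: Pd(dba)2 (10 mol%), DIFLUORPHOS (12 mol%), LiOAc (2 equiv), PhCF3, 50 °C
Reagents that add atoms: none
Why: Proposed new method: oxidative addition of the C4–OTf bond to zerovalent palladium should give a cationic vinyl complex of divalent palladium; acetate bound to that palladium attacks the silicon of the pendant ketene acetal, so the C5 enolate is generated only on palladium-bearing molecules (no free enolate, hence no acyl migration), and C(sp2)–C(sp3) reductive elimination forms the C4–C5 bond. The closest known reaction types are the palladium-catalysed α-arylation and α-alkenylation of silyl ketene acetals with aryl and alkenyl triflates under acetate or ZnF2 activation (including enantioselective arylations) and the intramolecular α-arylation of α-amino acid esters to quaternary centres; an intramolecular, enantioselective alkenylation of an α-acyloxy ester across an ester tether has not been shown. The butenolide closes in a 5-(enolexo) sense by reductive elimination from the six-membered palladacycle Pd–C4=C3–C2(=O)–O1–C5, so the 5-endo-trig problem of a direct addition–elimination at C4 does not arise. The C5 stereocentre is set by the chiral bisphosphine on palladium: both C5 epimers of 13 and both geometric isomers of 14 converge on the same palladium enolate, whose C- and O-bound forms should interconvert faster than they eliminate, so the mixture should be funnelled into one configuration; the sense of induction cannot be predicted, so the ligand antipode (or class) is chosen by screening to give the (2S) product, and the remote chroman centre should exert no bias. The step needs chemoselectivity, secured because C5 is the only enolisable carbon, and the correct alkene geometry (OTf cis to the C2 carbonyl), fixed in step 6.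

Step 11
Reactants: 15 tri-O-benzyl butenolide
Product: 16 methyl (2S)-3-(3,4-dihydroxyphenyl)-2-{[(3R)-3-hydroxy-2,2-dimethyl-3,4-dihydro-2H-chromen-6-yl]methyl}-4-methoxy-5-oxo-2,5-dihydrofuran-2-carboxylate
Conditions: H2 (1 atm), 10% Pd/C, EtOAc–MeOH, rt
Reagents that add atoms: none
Why: Catalytic hydrogenolysis of the two aryl benzyl ethers and the secondary benzyl ether; the tetrasubstituted push–pull C3=C4 bond and the methyl ester should survive, and no stereocentre is touched.

**Compound list**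

1 | 6-bromo-2,2-dimethyl-2H-chromene | CC1(C)C=Cc2cc(Br)ccc2O1 | starting material
2 | (3R,4R)-6-bromo-3,4-epoxy-2,2-dimethylchromane [(1aR,7bR)-6-bromo-2,2-dimethyl-1a,7b-dihydro-2H-oxireno[2,3-c]chromene] | CC1(C)[C@@H]2O[C@@H]2c3cc(Br)ccc3O1 | intermediate
3 | (3R)-6-bromo-2,2-dimethyl-3,4-dihydro-2H-chromen-3-ol | Brc1ccc2c(c1)C[C@@H](O)C(C)(C)O2 | intermediate
4 | (3R)-3-(benzyloxy)-6-bromo-2,2-dimethyl-3,4-dihydro-2H-chromene | Brc1ccc2c(c1)C[C@@H](OCc3ccccc3)C(C)(C)O2 | intermediate
5 | methyl oxirane-2-carboxylate (racemic) | COC(=O)C1CO1 | starting material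
6 | [(3R)-3-(benzyloxy)-2,2-dimethyl-3,4-dihydro-2H-chromen-6-yl]magnesium bromide | Br[Mg]c1ccc2c(c1)C[C@@H](OCc3ccccc3)C(C)(C)O2 | intermediate
7 | methyl (2RS)-3-[(3R)-3-(benzyloxy)-2,2-dimethyl-3,4-dihydro-2H-chromen-6-yl]-2-hydroxypropanoate | COC(=O)C(O)Cc1ccc2c(c1)C[C@@H](OCc3ccccc3)C(C)(C)O2 | intermediate
8 | tert-butyl 2-methoxyacetate | COCC(=O)OC(C)(C)C | starting material
9 | 3,4-bis(benzyloxy)benzoyl chloride | O=C(Cl)c1ccc(OCc2ccccc2)c(OCc2ccccc2)c1 | starting material
10 | tert-butyl (2RS)-3-[3,4-bis(benzyloxy)phenyl]-2-methoxy-3-oxopropanoate | COC(C(=O)OC(C)(C)C)C(=O)c1ccc(OCc2ccccc2)c(OCc2ccccc2)c1 | intermediate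
11 | tert-butyl (2E)-3-[3,4-bis(benzyloxy)phenyl]-2-methoxy-3-{[(trifluoromethyl)sulfonyl]oxy}prop-2-enoate | CO/C(C(=O)OC(C)(C)C)=C(/OS(=O)(=O)C(F)(F)F)c1ccc(OCc2ccccc2)c(OCc2ccccc2)c1 | intermediate
12 | (2E)-3-[3,4-bis(benzyloxy)phenyl]-2-methoxy-3-{[(trifluoromethyl)sulfonyl]oxy}prop-2-enoic acid | CO/C(C(=O)O)=C(/OS(=O)(=O)C(F)(F)F)c1ccc(OCc2ccccc2)c(OCc2ccccc2)c1 | intermediate
13 | methyl (2RS)-3-[(3R)-3-(benzyloxy)-2,2-dimethyl-3,4-dihydro-2H-chromen-6-yl]-2-{[(2E)-3-[3,4-bis(benzyloxy)phenyl]-2-methoxy-3-{[(trifluoromethyl)sulfonyl]oxy}prop-2-enoyl]oxy}propanoate | COC(=O)C(Cc1ccc2c(c1)C[C@@H](OCc3ccccc3)C(C)(C)O2)OC(=O)/C(OC)=C(\OS(=O)(=O)C(F)(F)F)c1ccc(OCc2ccccc2)c(OCc2ccccc2)c1 | intermediate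
14 | (1E/Z)-3-[(3R)-3-(benzyloxy)-2,2-dimethyl-3,4-dihydro-2H-chromen-6-yl]-1-methoxy-1-[(trimethylsilyl)oxy]prop-1-en-2-yl (2E)-3-[3,4-bis(benzyloxy)phenyl]-2-methoxy-3-{[(trifluoromethyl)sulfonyl]oxy}prop-2-enoate | COC(O[Si](C)(C)C)=C(Cc1ccc2c(c1)C[C@@H](OCc3ccccc3)C(C)(C)O2)OC(=O)/C(OC)=C(\OS(=O)(=O)C(F)(F)F)c1ccc(OCc2ccccc2)c(OCc2ccccc2)c1 | intermediate
15 | methyl (2S)-2-{[(3R)-3-(benzyloxy)-2,2-dimethyl-3,4-dihydro-2H-chromen-6-yl]methyl}-3-[3,4-bis(benzyloxy)phenyl]-4-methoxy-5-oxo-2,5-dihydrofuran-2-carboxylate | COC(=O)[C@@]1(Cc2ccc3c(c2)C[C@@H](OCc4ccccc4)C(C)(C)O3)OC(=O)C(OC)=C1c1ccc(OCc2ccccc2)c(OCc2ccccc2)c1 | intermediate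
16 | methyl (2S)-3-(3,4-dihydroxyphenyl)-2-{[(3R)-3-hydroxy-2,2-dimethyl-3,4-dihydro-2H-chromen-6-yl]methyl}-4-methoxy-5-oxo-2,5-dihydrofuran-2-carboxylate | COC(=O)[C@@]1(Cc2ccc3c(c2)C[C@@H](O)C(C)(C)O3)OC(=O)C(OC)=C1c1ccc(O)c(O)c1 | target

**Step count and risks**

Total steps: 11. Longest linear sequence: 8 steps (steps 1, 2, 3, 4, 8, 9, 10, 11).

Step 10 (Proposed new method). What may go wrong: silyl transfer to palladium or reductive elimination at the fully substituted C5 may be slower than protodesilylation back to 13 or β-hydride elimination of the palladium enolate, and facial discrimination at C5 may be poor. Fallback with known chemistry, the base-mediated aldol–lactonisation of two arylpyruvic esters followed by O-methylation. It sets out from 7 and comes back at 15.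
- Oxidation of 7 with Dess–Martin periodinane should give methyl 3-[(3R)-3-(benzyloxy)-2,2-dimethyl-3,4-dihydro-2H-chromen-6-yl]-2-oxopropanoate F1.
- The donor is made from commercial 3,4-bis(benzyloxy)benzaldehyde: Horner–Wadsworth–Emmons olefination with methyl 2-[(tert-butyldimethylsilyl)oxy]-2-(dimethoxyphosphoryl)acetate (LiCl, DBU, MeCN) should give methyl 3-[3,4-bis(benzyloxy)phenyl]-2-[(tert-butyldimethylsilyl)oxy]prop-2-enoate F2, and desilylation with Et3N·3HF should give methyl 3-[3,4-bis(benzyloxy)phenyl]-2-oxopropanoate F3.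
- F1 and an excess of F3 with DBU in MeCN should undergo aldol addition (benzylic carbon of F3 onto the ketone of F1) and lactonisation to the 3-hydroxybutenolide, methyl (2RS)-2-{[(3R)-3-(benzyloxy)-2,2-dimethyl-3,4-dihydro-2H-chromen-6-yl]methyl}-3-[3,4-bis(benzyloxy)phenyl]-4-hydroxy-5-oxo-2,5-dihydrofuran-2-carboxylate F4. It is expected as both C5 epimers, beside the crossed regioisomer and the homo-condensation products, which are removed by chromatography.
- O-Methylation of the acidic enol with Me3SiCHN2 (toluene–MeOH) should give 15 together with its epimer, methyl (2R)-2-{[(3R)-3-(benzyloxy)-2,2-dimethyl-3,4-dihydro-2H-chromen-6-yl]methyl}-3-[3,4-bis(benzyloxy)phenyl]-4-methoxy-5-oxo-2,5-dihydrofuran-2-carboxylate F5. The two are diastereomers and are separated by chromatography. This route has no control at C5 and costs half of the material.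

Step 9. What may go wrong: the lithium enolate may undergo 1,2-acyl shift from O1 to C5 (Chan rearrangement) or attack the enol triflate before it is silylated. Fallback that makes the ketene acetal without any enolate. It sets out from 7 and 12 and comes back at 15.
- 7 is oxidised to the keto ester F1 as above.
- The enol of F1 is O-acylated with acid 12 (EDC·HCl, DMAP cat., CH2Cl2) to the enol ester methyl (2Z)-3-[(3R)-3-(benzyloxy)-2,2-dimethyl-3,4-dihydro-2H-chromen-6-yl]-2-{[(2E)-3-[3,4-bis(benzyloxy)phenyl]-2-methoxy-3-{[(trifluoromethyl)sulfonyl]oxy}prop-2-enoyl]oxy}prop-2-enoate F6.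
- Rhodium-catalysed 1,4-hydrosilylation of the acrylate unit (Rh(PPh3)3Cl, Et3SiH, toluene) should give the triethylsilyl ketene acetal, the Et3Si analogue of 14, F7.
- F7 is taken through the conditions of step 10 to give 15.

Step 11. What may go wrong: slow cleavage of the hindered secondary benzyl ether, so that forcing conditions bring hydrogenolysis of the allylic C5–O1 lactone bond or saturation of the C3=C4 bond. Fallback: non-reductive Lewis-acid debenzylation with BCl3 and pentamethylbenzene as cation trap (CH2Cl2, −78 °C). It sets out from 15 and arrives directly at 16, and makes no new compound.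

**Further compounds**

F1 | step 10 | methyl 3-[(3R)-3-(benzyloxy)-2,2-dimethyl-3,4-dihydro-2H-chromen-6-yl]-2-oxopropanoate | COC(=O)C(=O)Cc1ccc2c(c1)C[C@@H](OCc3ccccc3)C(C)(C)O2
F2 | step 10 | methyl 3-[3,4-bis(benzyloxy)phenyl]-2-[(tert-butyldimethylsilyl)oxy]prop-2-enoate | COC(=O)C(O[Si](C)(C)C(C)(C)C)=Cc1ccc(OCc2ccccc2)c(OCc2ccccc2)c1
F3 | step 10 | methyl 3-[3,4-bis(benzyloxy)phenyl]-2-oxopropanoate | COC(=O)C(=O)Cc1ccc(OCc2ccccc2)c(OCc2ccccc2)c1
F4 | step 10 | methyl (2RS)-2-{[(3R)-3-(benzyloxy)-2,2-dimethyl-3,4-dihydro-2H-chromen-6-yl]methyl}-3-[3,4-bis(benzyloxy)phenyl]-4-hydroxy-5-oxo-2,5-dihydrofuran-2-carboxylate | COC(=O)C1(Cc2ccc3c(c2)C[C@@H](OCc4ccccc4)C(C)(C)O3)OC(=O)C(O)=C1c1ccc(OCc2ccccc2)c(OCc2ccccc2)c1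
F5 | step 10 | methyl (2R)-2-{[(3R)-3-(benzyloxy)-2,2-dimethyl-3,4-dihydro-2H-chromen-6-yl]methyl}-3-[3,4-bis(benzyloxy)phenyl]-4-methoxy-5-oxo-2,5-dihydrofuran-2-carboxylate | COC(=O)[C@]1(Cc2ccc3c(c2)C[C@@H](OCc4ccccc4)C(C)(C)O3)OC(=O)C(OC)=C1c1ccc(OCc2ccccc2)c(OCc2ccccc2)c1
F6 | step 9 | methyl (2Z)-3-[(3R)-3-(benzyloxy)-2,2-dimethyl-3,4-dihydro-2H-chromen-6-yl]-2-{[(2E)-3-[3,4-bis(benzyloxy)phenyl]-2-methoxy-3-{[(trifluoromethyl)sulfonyl]oxy}prop-2-enoyl]oxy}prop-2-enoate | COC(=O)/C(=C/c1ccc2c(c1)C[C@@H](OCc3ccccc3)C(C)(C)O2)OC(=O)/C(OC)=C(\OS(=O)(=O)C(F)(F)F)c1ccc(OCc2ccccc2)c(OCc2ccccc2)c1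
F7 | step 9 | (1E/Z)-3-[(3R)-3-(benzyloxy)-2,2-dimethyl-3,4-dihydro-2H-chromen-6-yl]-1-methoxy-1-[(triethylsilyl)oxy]prop-1-en-2-yl (2E)-3-[3,4-bis(benzyloxy)phenyl]-2-methoxy-3-{[(trifluoromethyl)sulfonyl]oxy}prop-2-enoate | COC(O[Si](CC)(CC)CC)=C(Cc1ccc2c(c1)C[C@@H](OCc3ccccc3)C(C)(C)O2)OC(=O)/C(OC)=C(\OS(=O)(=O)C(F)(F)F)c1ccc(OCc2ccccc2)c(OCc2ccccc2)c1
F0 | step 11 | none | none
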